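## Analysis of the target

1. The target is a germacranolide. In the usual numbering C1–C10 form the ten-membered carbocycle, C14 is the methyl on C10 and C15 is the hydroxymethyl carbon on C4. C11–C13 are the propionate unit on C7, C12 closes a γ-lactone onto O6, and O8 carries the 2-(acetoxymethyl)acrylate.
2. In both ring alkenes, C1=C10 (E) and C4=C5 (Z by CIP only because of O15), the ring bonds are trans. The carbocycle is therefore a strained (E,E)-cyclodeca-1,5-diene.
3. The four stereocentres are contiguous: C6 (R), C7 (R), C8 (S) and C11 (S). H6 and H7 are anti (trans-fused lactone), O8 lies on the side of H7, and C13 is trans to C8 on the lactone, which is the more stable position at the only epimerisable centre.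
4. Several groups are sensitive. The 1,5-diene cyclises transannularly with acid and undergoes Cope rearrangement on strong heating. A free 8-OH can translactonise under base, and O6 is an allylic carboxylate. The side chain is both a Michael acceptor and an allylic acetate, so it must come late.
5. The hard part is to close a ten-membered ring that holds two trans trisubstituted alkenes while C6 and C7 are set next to C8, whose oxygen no cheap terpene of the chiral pool provides.
6. The feature that is exploited is the array O6–C6(–C5)–C7–C11(C12)(C13). C6 is a carbinol carbon flanked by the C4/C5 unsaturation and bonded to C7, which bears a three-carbon branch. This is the retron of a [2,3]-Wittig rearrangement in which O6 was once bound to C12.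
7. In addition, O6–C6–C5=C4–C15–O15 is a (Z)-2-ene-1,4-diol, the retron of a hydroxyl-directed trans-hydrometalation of a C4≡C5 alkyne. An alkyne at this place also decides where the carbanion of the rearrangement forms.

## Retrosynthetic reasoning

**Side chain and C15.** The O8–acyl bond is cut (31 from 28 and 30), and C15 is kept as an aldehyde until the last step (32 from 31). The acrylate tolerates neither strong base, aluminium hydrides nor Pd(0), so it has to come late. With C15 as an enal, O8 is the only hydroxyl in 28 and O15 needs no protecting group. The forward steps only need chemoselectivity: acylation of a single alcohol, then 1,2-reduction of an aldehyde beside three esters.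

**C4–C15.** The formyl carbon of 27 is removed to leave the vinyl iodide 26. This takes one carbon and one oxygen out of all earlier intermediates. The forward carbonylative formylation must keep the alkene geometry.

**Lactone (O6–C12 and the oxidation level of C12).** Compound 26 goes back through its C11 epimer mixture 25 to the 1,4-diol 23, and then to the isopropenyl alcohol 21. C11 is the one centre that equilibrates to the wanted configuration, so it needs no control when it is formed. The forward steps are anti-Markovnikov hydration of the only 1,1-disubstituted alkene, oxidative lactonisation and base equilibration.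

**C4=C5.** The (Z)-γ-iodoallylic alcohol 21 is traced to the propargylic alcohol 19. Addition of H to C5 and of the metal to C4, anti and directed by O6, gives exactly the ring-trans alkene with the C4 substituent cis to C6. No separate synthesis of this trisubstituted alkene is needed.

**Key disconnection, C6–C7.** In 19 the ring bond C6–C7 is cut and O6 is reconnected to C12, which gives the 13-membered allyl propargyl ether 17. Cutting here has three advantages:

- It removes the strained ring and two stereocentres at once.
- It leaves a precursor with a single stereocentre (C8) and an unstrained ring.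
- It places the carbanion at the only doubly activated C–H.

The forward step must form C6–C7, break O–C12, and relay C8 to C7 and C6.

**Ring of 17.** The ring is opened at C4≡C5 to the methyl-capped diyne 16. A 13-membered cycloalkyne is an easy case for alkyne metathesis, and the alkenes are not touched.

**C1–C2 and C10–C14.** Compound 16 is split at the sp2–sp3 bond C1–C2 into vinyl iodide 12 and iodide 14 (from 13). Compound 12 comes from the terminal alkyne 10 (silyl ether of 9) by methyl-metalation, which sets C1=C10 as E and brings in C14.

**C8–C9 and the western end.** Alcohol 9 is cut at C8–C9 into enal 7 and the three-carbon boronate 8. This is the only step that creates absolute configuration. Enal 7 comes from iodide 5 by formylation, 5 from 3 and 4 by ether formation, and 3 from 1 by the same methyl-metalation, which sets C7=C11 as E.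

## Alternatives that were turned down

**Alternative 1:** This is the textbook route: cut C6–C7 without a tether. The forward step is an intramolecular Nozaki–Hiyama–Kishi or Barbier allylation of the bromo enal A1, which gives the α-methylene lactone A2.

- A1 must already hold both ring alkenes, O15, C8 and a (Z)-2-(bromomethyl)enoate, so the precursor is no simpler than the product.
- The allylmetal is configurationally labile, and the open ten-membered transition state has no element that ties the face of C7 to C8.
- The entropic and strain costs fall on the same step as C–C bond formation.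
- A2 still needs a conjugate reduction to set C11.
- It is also the route most chemists would draw first.

**Alternative 2:** Keep a temporary C5–C10 bond. The forward step is an enolate-assisted seven-centre (vinylogous Grob) fragmentation of the trans-decalin mesylate aldehyde A3. The C15 aldehyde enolate pushes and the equatorial C1 mesylate leaves, which gives 27 directly.

- The mechanism fits well. The chair geometry (C2–C1–C10–C9 and C3–C4–C5–C6 both anti) would give both trans alkenes, and C15 emerges as the enal.
- It was turned down for step economy. A3 has eight stereocentres, and the commercially available eudesmanolides lack the C8 oxygen.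
- Installing O1, the C4 formyl group and O8 on a decalin each costs several steps.
- The way to the precursor would cost more than the fragmentation wins.

**Alternative 3:** Form C2–C3 by an anionic oxy-Cope rearrangement of the trans-1,2-dialkenylcyclohexanol A4. The ten-membered enolate would be trapped as the enol triflate A5, and C14 would come from methyl cross-coupling.

- A4 carries six stereocentres on one cyclohexane.
- Its ketone precursor has two β-oxygen leaving groups (O6 and O8) and would eliminate easily.
- The potassium alkoxide conditions enolise and open the lactone, so the lactone would have to be masked.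
- Two further steps are needed to turn the C10 oxygen into a methyl group.
- All hard stereocentres have to exist before the key step, so the step builds only the ring.

Key step: step 10

Remark: germacranolide locants (C1–C15) are used in all explanations. C11 is written without configuration in 22–25, because both epimers are carried on to the equilibration in step 14.

## Steps

**Step 1**
Reactants: 1 prop-2-yn-1-ol
Product: 3 (E)-3-iodo-2-methylprop-2-en-1-ol, via alkenylalane 2 (not isolated)
Conditions: Me3Al (3 equiv), Cp2ZrCl2 (25 mol %), CH2Cl2, 0 °C → rt; then I2, THF, −30 °C; aq K2CO3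
Reagents that add atoms: trimethylaluminium C[Al](C)C; iodine II
Why: Zirconium-catalysed syn-carboalumination (Negishi) puts the methyl (C13) on the internal carbon and aluminium on the terminus. Iodinolysis with retention gives the E iodide, so C12 will be trans to C8.

**Step 2**
Reactants: 3 (E)-3-iodo-2-methylprop-2-en-1-ol; 4 1-bromobut-2-yne
Product: 5 (E)-3-(but-2-yn-1-yloxy)-1-iodo-2-methylprop-1-ene
Conditions: NaH, THF–DMF, 0 °C → rt
Reagents that add atoms: none
Why: This is a Williamson ether synthesis on a primary propargylic bromide. It installs the temporary C12–O–C6 link at the outset, so O12 never needs a protecting group.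

**Step 3**
Reactants: 5 (E)-3-(but-2-yn-1-yloxy)-1-iodo-2-methylprop-1-ene
Product: 7 (E)-4-(but-2-yn-1-yloxy)-3-methylbut-2-enal, via alkenylmagnesium chloride 6 (not isolated)
Conditions: i-PrMgCl·LiCl, THF, −20 → 0 °C; then DMF, 0 °C → rt; H2O
Reagents that add atoms: N,N-dimethylformamide CN(C)C=O
Why: Iodine–magnesium exchange on alkenyl iodides goes with retention and is helped by the allylic ether oxygen. The Grignard reagent is not basic enough to metalate the propargylic OCH2, and Bouveault formylation then delivers C8.

**Step 4**
Reactants: 7 (E)-4-(but-2-yn-1-yloxy)-3-methylbut-2-enal; 8 allenylboronic acid pinacol ester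
Product: 9 (4S,5E)-7-(but-2-yn-1-yloxy)-6-methylhept-5-en-1-yn-4-ol
Conditions: (S)-TRIP (10 mol %), 4 Å MS, toluene, −20 °C
Reagents that add atoms: none
Why: This is a chiral phosphoric acid-catalysed propargylation through a closed six-membered SE2′ transition state. By analogy with aryl and alkenyl aldehydes, the (S)-acid should direct attack to the Si face and set C8 as S. The antipodal acid is equally available should the sense be opposite.

**Step 5**
Reactants: 9 (4S,5E)-7-(but-2-yn-1-yloxy)-6-methylhept-5-en-1-yn-4-ol
Product: 10 TBS ether of 9
Conditions: TBSCl, imidazole, DMF, rt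
Reagents that add atoms: tert-butyldimethylsilyl chloride CC(C)(C)[Si](C)(C)Cl
Why: This is a standard silylation. The group survives organoaluminium, organolithium and aluminium hydride reagents, and its bulk sharpens the facial bias in step 10.

**Step 6**
Reactants: 10 TBS ether of 9
Product: 12 (1E,4S,5E)-7-(but-2-yn-1-yloxy)-4-(tert-butyldimethylsilyloxy)-1-iodo-2,6-dimethylhepta-1,5-diene, via alkenylalane 11 (not isolated)
Conditions: Me3Al (2.5 equiv), Cp2ZrCl2 (30 mol %), CH2Cl2, 0 °C → rt; then I2, THF, −30 °C; aq K2CO3
Reagents that add atoms: trimethylaluminium C[Al](C)C; iodine II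
Why: This second Negishi carboalumination–iodination takes place at the terminal alkyne, which reacts much faster than the internal butynyl ether. Syn addition sets C1=C10 as E and brings in C14.

**Step 7**
Reactants: 13 pent-3-yn-1-ol
Product: 14 5-iodopent-2-yne
Conditions: I2, PPh3, imidazole, CH2Cl2, 0 °C
Reagents that add atoms: iodine II
Why: This is an Appel-type iodination of a primary alcohol, and no other functional group is present.

**Step 8**
Reactants: 14 5-iodopent-2-yne; 12 vinyl iodide of step 6
Product: 16 (6E,9S,10E)-12-(but-2-yn-1-yloxy)-9-(tert-butyldimethylsilyloxy)-7,11-dimethyldodeca-6,10-dien-2-yne, via pent-3-ynylzinc iodide 15 (not isolated)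
Conditions: 14, Zn dust, LiCl, THF, 40 °C; then 12, Pd(dppf)Cl2 (5 mol %), THF, rt
Reagents that add atoms: none
Why: Zinc inserts into the primary alkyl iodide. The Negishi sp3–sp2 coupling of homopropargylic zinc reagents with E-alkenyl iodides is a standard terpenoid bond formation, and it keeps the alkene geometry (C1–C2).

**Step 9**
Reactants: 16 open-chain diyne of step 8
Product: 17 (3E,5S,7E)-5-(tert-butyldimethylsilyloxy)-3,7-dimethyl-1-oxacyclotrideca-3,7-dien-11-yne
Conditions: [Mo(≡CC6H4-4-OMe)(OSiPh3)3] (5 mol %), 5 Å MS, toluene (2 mM), rt → 50 °C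
Reagents that add atoms: none
Why: In this ring-closing alkyne metathesis the 13-membered cycloalkyne is unstrained. Molybdenum alkylidynes leave alkenes, ethers and silyl ethers alone, and the sieves remove the volatile alkyne to drive the closure.

**Step 10**
Reactants: 17 13-membered allyl propargyl ether
Product: 19 (1S,6E,9S,10S)-9-(tert-butyldimethylsilyloxy)-7-methyl-10-(prop-1-en-2-yl)cyclodec-6-en-2-yn-1-ol (ring C1 = C6, C9 = C8, C10 = C7), via C6-lithiated ether 18 (not isolated)
Conditions: n-BuLi (1.5 equiv), THF–pentane, −78 → −20 °C; H2O at −78 °C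
Reagents that add atoms: none
Why: This is a [2,3]-Wittig rearrangement run transannularly: the base removes a C6 proton, the only C–H that is both α to the ether oxygen and propargylic, so the carbanion forms at C6 and not at C12 (where loss of the C8 silyloxy group would follow), and C6 then bonds to C7 through a five-membered envelope transition state while O–C12 breaks and C11=C12 forms. The closest known reaction type is the ring contraction of 13-membered allyl propargyl and bis-allyl ethers to ten-membered homoallylic alcohols. The ten-membered carbocycle is closed by a transannular 13→10 contraction, so the entropic price of the medium ring was already paid in the unstrained closure of step 9, and O, C12 and C11 leave the ring as the alkoxide and the isopropenyl group. C7 is controlled by C8: allylic 1,3-strain with the C13 methyl holds H8 in the plane of C7=C11, the ring bond C8–C9 points into the ring and the silyloxy group outwards, so C6 can reach only the inner face, anti to the C8–O bond. C6 is controlled by the E geometry of C7=C11 and by the exo position of the alkynyl arm in the envelope, which gives the anti product (H6 and H7 anti), the relation needed for the trans-lactone. The step needs the [2,3] shift to win over the [1,2] shift, which the low temperature and the short C6···C7 distance in the ring secure, and it needs O8→O6 silyl migration to be absent, which the lithium counter-ion and the cold quench secure.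

**Step 11**
Reactants: 19 cyclodecenynol of step 10
Product: 21 (1S,2Z,6E,9S,10S)-9-(tert-butyldimethylsilyloxy)-3-iodo-7-methyl-10-(prop-1-en-2-yl)cyclodeca-2,6-dien-1-ol, via cyclic alkenylalanate 20 (not isolated)
Conditions: Red-Al (2.5 equiv), Et2O, 0 °C → rt; EtOAc; then I2, THF, −78 °C
Reagents that add atoms: iodine II
Why: In this hydroxyl-directed trans-hydroalumination of a propargylic alcohol, hydride goes to C5 and aluminium to C4 within a five-membered alkoxyalanate. Iodinolysis with retention gives the ring-trans C4=C5 with iodine cis to C6, and release of alkyne strain helps.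

**Step 12**
Reactants: 21 vinyl iodide of step 11
Product: 23 (1S,2Z,6E,9S,10S)-9-(tert-butyldimethylsilyloxy)-10-(1-hydroxypropan-2-yl)-3-iodo-7-methylcyclodeca-2,6-dien-1-ol (both C11 epimers), via B-alkyl-9-BBN adduct 22 (not isolated)
Conditions: 9-BBN (2.5 equiv), THF, 0 °C → rt; then H2O2, aq NaOH, 0 °C
Reagents that add atoms: hydrogen peroxide OO
Why: In this hydroboration–oxidation 9-BBN picks the only 1,1-disubstituted alkene over the trisubstituted alkene and the iodoalkene, and places boron on C12. C11 forms without reliable control and is corrected in step 14.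

**Step 13**
Reactants: 23 1,4-diol of step 12
Product: 25 (6S,7S,8S)-8-(tert-butyldimethylsilyloxy)-4-iodo-15-norgermacra-1(10)E,4Z-dien-12,6-olide (both C11 epimers), via lactol 24 (not isolated)
Conditions: TEMPO (20 mol %), PhI(OAc)2 (2.5 equiv), CH2Cl2, rt
Reagents that add atoms: none
Why: In this oxoammonium-mediated oxidative lactonisation of a 1,4-diol the primary alcohol is oxidised first. O6 captures the aldehyde as the lactol, which is then oxidised to the trans-fused lactone fixed by C6 and C7.

**Step 14**
Reactants: 25 lactone as C11 epimer mixture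
Product: 26 (6S,7S,8S,11S)-8-(tert-butyldimethylsilyloxy)-4-iodo-15-norgermacra-1(10)E,4Z-dien-12,6-olide
Conditions: DBU, toluene, 80 °C
Reagents that add atoms: none
Why: This is a thermodynamic epimerisation through the lactone enolate. C11–H is the only acidic C–H, and the epimer with C13 trans to C8 is the more stable one, so C11 should converge on S. The temperature stays well below that of the Cope rearrangement.

**Step 15**
Reactants: 26 (11S)-iodo lactone
Product: 27 (6R,7S,8S,11S)-8-(tert-butyldimethylsilyloxy)-15-oxogermacra-1(10)E,4Z-dien-12,6-olide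
Conditions: Pd(PPh3)4 (5 mol %), CO (1–3 bar), Bu3SnH (slow addition), THF, 50 °C
Reagents that add atoms: carbon monoxide [C-]#[O+]
Why: In this palladium-catalysed carbonylative formylation of an alkenyl iodide, oxidative addition, CO insertion and hydride transfer all proceed with retention. C15 therefore ends up cis to C6. O6 is already acylated and cannot trap the acylpalladium.

**Step 16**
Reactants: 27 silyl ether enal
Product: 28 (6R,7R,8S,11S)-8-hydroxy-15-oxogermacra-1(10)E,4Z-dien-12,6-olide
Conditions: HF·pyridine, pyridine, THF, 0 °C → rt
Reagents that add atoms: none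
Why: Buffered fluoride desilylation avoids both strong acid (transannular cyclisation of the diene) and free alkoxide (translactonisation to O8).

**Step 17**
Reactants: 29 2-(bromomethyl)acrylic acid
Product: 30 2-(acetoxymethyl)acrylic acid
Conditions: KOAc, DMF, rt; then dilute HCl
Reagents that add atoms: potassium acetate CC(=O)[O-].[K+]
Why: Acetate displaces an activated allylic bromide, and SN2 and SN2′ attack give the same product.

**Step 18**
Reactants: 28 8-hydroxy enal; 30 2-(acetoxymethyl)acrylic acid
Product: 31 (6R,7R,8S,11S)-8-[2-(acetoxymethyl)acryloyloxy]-15-oxogermacra-1(10)E,4Z-dien-12,6-olide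
Conditions: DCC, DMAP (10 mol %), CH2Cl2, 0 °C
Reagents that add atoms: none
Why: In this Steglich esterification O8 is the only hydroxyl in 28, because C15 is still an aldehyde. Configuration at C8 is retained, since only the O–H bond reacts.

**Step 19**
Reactants: 31 ester enal
Product: 32 target, (6R,7R,8S,11S)-8-[2-(acetoxymethyl)acryloyloxy]-15-hydroxygermacra-1(10)E,4Z-dien-12,6-olide
Conditions: NaBH4, CeCl3·7H2O, MeOH, −78 °C
Reagents that add atoms: none
Why: The Luche reduction gives fast 1,2-reduction of the enal, while the lactone, the acetate and the acrylate are left alone at low temperature.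

## Compound list

1 | prop-2-yn-1-ol | C#CCO | starting material
2 | dimethylaluminium (E)-3-(dimethylalumanyl)-2-methylprop-2-en-1-olate | C[Al](C)OC/C(C)=C/[Al](C)C | intermediate (not isolated)
3 | (E)-3-iodo-2-methylprop-2-en-1-ol | OC/C(C)=C/I | intermediate
4 | 1-bromobut-2-yne | CC#CCBr | starting material
5 | (E)-3-(but-2-yn-1-yloxy)-1-iodo-2-methylprop-1-ene | CC#CCOC/C(C)=C/I | intermediate
6 | (E)-3-(but-2-yn-1-yloxy)-2-methylprop-1-enylmagnesium chloride | CC#CCOC/C(C)=C/[Mg]Cl | intermediate (not isolated)
7 | (E)-4-(but-2-yn-1-yloxy)-3-methylbut-2-enal | CC#CCOC/C(C)=C/C=O | intermediate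
8 | allenylboronic acid pinacol ester | C=C=CB1OC(C)(C)C(C)(C)O1 | starting material
9 | (4S,5E)-7-(but-2-yn-1-yloxy)-6-methylhept-5-en-1-yn-4-ol | C#CC[C@H](O)/C=C(C)/COCC#CC | intermediate
10 | TBS ether of 9 | C#CC[C@H](O[Si](C)(C)C(C)(C)C)/C=C(C)/COCC#CC | intermediate
11 | (E)-alkenyl(dimethyl)alane from 10 | C[Al](C)/C=C(C)/C[C@H](O[Si](C)(C)C(C)(C)C)/C=C(C)/COCC#CC | intermediate (not isolated)
12 | (1E,4S,5E)-7-(but-2-yn-1-yloxy)-4-(tert-butyldimethylsilyloxy)-1-iodo-2,6-dimethylhepta-1,5-diene | I/C=C(C)/C[C@H](O[Si](C)(C)C(C)(C)C)/C=C(C)/COCC#CC | intermediate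
13 | pent-3-yn-1-ol | CC#CCCO | starting material
14 | 5-iodopent-2-yne | CC#CCCI | intermediate
15 | pent-3-ynylzinc iodide | CC#CCC[Zn]I | intermediate (not isolated)
16 | (6E,9S,10E)-12-(but-2-yn-1-yloxy)-9-(tert-butyldimethylsilyloxy)-7,11-dimethyldodeca-6,10-dien-2-yne | CC#CCC/C=C(C)/C[C@H](O[Si](C)(C)C(C)(C)C)/C=C(C)/COCC#CC | intermediate
17 | (3E,5S,7E)-5-(tert-butyldimethylsilyloxy)-3,7-dimethyl-1-oxacyclotrideca-3,7-dien-11-yne | O1CC#CCC/C=C(C)/C[C@H](O[Si](C)(C)C(C)(C)C)/C=C(C)/C1 | intermediate
18 | C6-lithiated 17 | [Li]C1C#CCC/C=C(C)/C[C@H](O[Si](C)(C)C(C)(C)C)/C=C(C)/CO1 | intermediate (not isolated)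
19 | (1S,6E,9S,10S)-9-(tert-butyldimethylsilyloxy)-7-methyl-10-(prop-1-en-2-yl)cyclodec-6-en-2-yn-1-ol | CC(C)(C)[Si](C)(C)O[C@H]1C/C(C)=C/CCC#C[C@@H](O)[C@@H]1C(C)=C | intermediate
20 | sodium cyclic alkenylalanate (Al bound to C4 and O6) | CC(C)(C)[Si](C)(C)O[C@H]1C/C(C)=C/CC/C2=C/[C@@H](O[Al-]2(OCCOC)OCCOC)[C@@H]1C(C)=C.[Na+] | intermediate (not isolated)
21 | (1S,2Z,6E,9S,10S)-9-(tert-butyldimethylsilyloxy)-3-iodo-7-methyl-10-(prop-1-en-2-yl)cyclodeca-2,6-dien-1-ol | CC(C)(C)[Si](C)(C)O[C@H]1C/C(C)=C/CC/C(I)=C/[C@@H](O)[C@@H]1C(C)=C | intermediate
22 | B-alkyl-9-BBN adduct of 21 (boron on C12, C11 epimers) | CC(C)(C)[Si](C)(C)O[C@H]1C/C(C)=C/CC/C(I)=C/[C@@H](O)[C@@H]1C(C)CB2C3CCCC2CCC3 | intermediate (not isolated)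
23 | (1S,2Z,6E,9S,10S)-9-(tert-butyldimethylsilyloxy)-10-(1-hydroxypropan-2-yl)-3-iodo-7-methylcyclodeca-2,6-dien-1-ol (C11 epimers) | CC(C)(C)[Si](C)(C)O[C@H]1C/C(C)=C/CC/C(I)=C/[C@@H](O)[C@@H]1C(C)CO | intermediate
24 | 12,6-lactol of 23 (C11 and C12 epimers) | CC(C)(C)[Si](C)(C)O[C@H]1C/C(C)=C/CC/C(I)=C/[C@H]2OC(O)C(C)[C@H]12 | intermediate (not isolated)
25 | (6S,7S,8S)-8-(tert-butyldimethylsilyloxy)-4-iodo-15-norgermacra-1(10)E,4Z-dien-12,6-olide (C11 epimers) | CC(C)(C)[Si](C)(C)O[C@H]1C/C(C)=C/CC/C(I)=C/[C@H]2OC(=O)C(C)[C@H]12 | intermediate
26 | (6S,7S,8S,11S)-8-(tert-butyldimethylsilyloxy)-4-iodo-15-norgermacra-1(10)E,4Z-dien-12,6-olide | CC(C)(C)[Si](C)(C)O[C@H]1C/C(C)=C/CC/C(I)=C/[C@H]2OC(=O)[C@@H](C)[C@H]12 | intermediate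
27 | (6R,7S,8S,11S)-8-(tert-butyldimethylsilyloxy)-15-oxogermacra-1(10)E,4Z-dien-12,6-olide | CC(C)(C)[Si](C)(C)O[C@H]1C/C(C)=C/CC/C(C=O)=C/[C@H]2OC(=O)[C@@H](C)[C@H]12 | intermediate
28 | (6R,7R,8S,11S)-8-hydroxy-15-oxogermacra-1(10)E,4Z-dien-12,6-olide | O[C@H]1C/C(C)=C/CC/C(C=O)=C/[C@H]2OC(=O)[C@@H](C)[C@H]12 | intermediate
29 | 2-(bromomethyl)acrylic acid | C=C(CBr)C(=O)O | starting material
30 | 2-(acetoxymethyl)acrylic acid | C=C(COC(C)=O)C(=O)O | intermediate
31 | (6R,7R,8S,11S)-8-[2-(acetoxymethyl)acryloyloxy]-15-oxogermacra-1(10)E,4Z-dien-12,6-olide | C=C(COC(C)=O)C(=O)O[C@H]1C/C(C)=C/CC/C(C=O)=C/[C@H]2OC(=O)[C@@H](C)[C@H]12 | intermediate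
32 | (6R,7R,8S,11S)-8-[2-(acetoxymethyl)acryloyloxy]-15-hydroxygermacra-1(10)E,4Z-dien-12,6-olide (CNP0291063.1) | C=C(COC(C)=O)C(=O)O[C@H]1C/C(C)=C/CC/C(CO)=C/[C@H]2OC(=O)[C@@H](C)[C@H]12 | target

## Step count and least certain steps

Total step count: 19.
Longest linear sequence: 17 steps (1–6, 8–16, 18, 19). Steps 7 and 17 are one-step side branches.

**Step 10 (key step).** The most likely failure is erosion of the anti preference at C6. The alkynyl arm is part of the ring and may be forced into the endo position of the envelope, and a radical-pair [1,2] shift gains ground if the anion has to be warmed. The control of C7 by C8 rests on allylic strain and is the safer element.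
Fallback: C6 is set by SN2 inversion instead of by the sigmatropic transition state. Starting from 17, the ring contraction is accepted as it comes and the C6-epimeric cyclodecenynol F1 is isolated. A Mitsunobu reaction with 4-nitrobenzoic acid inverts the propargylic centre to the 4-nitrobenzoate F2. Methanolysis with K2CO3 in MeOH then returns to the route at 19.

**Step 4.** The most likely failure is insufficient enantioselectivity. The β,β-disubstituted enal offers the catalyst a less differentiated pocket than aryl aldehydes do, and an uncatalysed background allenylboration may compete.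
Fallback: resolution takes the place of asymmetric catalysis. Starting from 7, a zinc Barbier reaction with propargyl bromide gives the racemic homopropargylic alcohol F3. A lipase (class: serine hydrolase, for example from Candida antarctica B or Burkholderia cepacia) with vinyl acetate should acetylate the R enantiomer to the (R)-acetate F4. The S alcohol is left, and this is 9.

**Step 15.** The most likely failures are two. The first is premature hydride transfer to the alkenylpalladium before CO insertion (hydrodeiodination). The second is ionisation of the allylic C6–O carboxylate by Pd(0), which would open the lactone.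
Fallback: the polarity is reversed and Pd(0) is avoided. Starting from 26, a Nozaki–Hiyama–Kishi reaction (CrCl2, cat. NiCl2, DMF) with paraformaldehyde gives the 15-hydroxy silyl ether F5. Oxidation with MnO2 rejoins the route at 27.

**Step 18.** The most likely failure is attack of the nucleophilic catalyst on the 2-(acetoxymethyl)acrylate unit (SN2′ loss of acetate, then oligomerisation). This can outrun acylation of the hindered secondary O8.
Fallback: the ester bond is made first and the acetate is introduced afterwards. Starting from 29, oxalyl chloride with cat. DMF gives 2-(bromomethyl)acryloyl chloride F6. This acylates 28 with 2,4,6-collidine and no nucleophilic catalyst to give the 8-O-[2-(bromomethyl)acrylate] F7. KOAc with 18-crown-6 in MeCN then displaces bromide and returns to the route at 31.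

## Further compounds

F1 | step 10 | C6 epimer of 19 | CC(C)(C)[Si](C)(C)O[C@H]1C/C(C)=C/CCC#C[C@H](O)[C@@H]1C(C)=C
F2 | step 10 | 4-nitrobenzoate of 19 | CC(C)(C)[Si](C)(C)O[C@H]1C/C(C)=C/CCC#C[C@@H](OC(=O)c2ccc(cc2)[N+](=O)[O-])[C@@H]1C(C)=C
F3 | step 4 | racemic (E)-7-(but-2-yn-1-yloxy)-6-methylhept-5-en-1-yn-4-ol | C#CCC(O)/C=C(C)/COCC#CC
F4 | step 4 | (4R,5E)-7-(but-2-yn-1-yloxy)-6-methylhept-5-en-1-yn-4-yl acetate | C#CC[C@@H](OC(C)=O)/C=C(C)/COCC#CC
F5 | step 15 | (6R,7S,8S,11S)-8-(tert-butyldimethylsilyloxy)-15-hydroxygermacra-1(10)E,4Z-dien-12,6-olide | CC(C)(C)[Si](C)(C)O[C@H]1C/C(C)=C/CC/C(CO)=C/[C@H]2OC(=O)[C@@H](C)[C@H]12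
F6 | step 18 | 2-(bromomethyl)acryloyl chloride | C=C(CBr)C(=O)Cl
F7 | step 18 | (6R,7R,8S,11S)-8-[2-(bromomethyl)acryloyloxy]-15-oxogermacra-1(10)E,4Z-dien-12,6-olide | C=C(CBr)C(=O)O[C@H]1C/C(C)=C/CC/C(C=O)=C/[C@H]2OC(=O)[C@@H](C)[C@H]12
A1 | alternative 1 | open-chain bromo enal, methyl (Z)-2-(bromomethyl)enoate with C8 (S) silyl ether | O=C/C=C(CO[Si](C)(C)C(C)(C)C)/CC/C=C(C)/C[C@H](O[Si](C)(C)C(C)(C)C)/C=C(CBr)/C(=O)OC
A2 | alternative 1 | 8,15-bis(silyloxy)germacra-1(10),4,11(13)-trien-12,6-olide | CC(C)(C)[Si](C)(C)O[C@H]1C/C(C)=C/CC/C(CO[Si](C)(C)C(C)(C)C)=C/[C@H]2OC(=O)C(=C)[C@H]12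
A3 | alternative 2 | 1β-mesyloxy-8α-silyloxy-15-oxo-5αH-eudesman-12,6α-olide (C4 epimers) | C[C@@H]1C(=O)O[C@H]2[C@H]1[C@@H](O[Si](C)(C)C(C)(C)C)C[C@@]3(C)[C@H](OS(C)(=O)=O)CCC(C=O)[C@H]23
A4 | alternative 3 | lactone-fused trans-1,2-dialkenylcyclohexanol (10-hydroxy-14-nor-elemane type) | C=C[C@]1(O)C[C@H](O[Si](C)(C)C(C)(C)C)[C@H]2[C@H](C)C(=O)O[C@@H]2[C@H]1C(=C)CO[Si](C)(C)C(C)(C)C
A5 | alternative 3 | ten-membered C10 enol triflate | CC(C)(C)[Si](C)(C)O[C@H]1C/C(OS(=O)(=O)C(F)(F)F)=C/CC/C(CO[Si](C)(C)C(C)(C)C)=C/[C@H]2OC(=O)[C@@H](C)[C@H]12
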